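**Strategy.** In daucane numbering (C1 angular quaternary carbon, C4 isopropyl carbinol, C5 ring-fusion CH, C6 ester carbinol, C10 ketone) the route rests on cutting the seven-membered ring at C1–C10 and C5–C6, the two bonds flanking the C1–C5 bond shared with the cyclopentane. With C4 as a ketone, C1 and C5 are its β- and α-carbons, so one copper-catalysed enantioselective conjugate addition–aldol cascade on 3-methylcyclopent-2-en-1-one attaches a vinyl unit (C10) to C1 and an aldehyde (C6–C9) to C5, anti across the ring, setting C1, C5 and C6 together. The precursors are just the enone, a silylvinylalane and a pentenal. Ring-closing metathesis and a singlet-oxygen ene transposition complete the enone.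

Key step: step 2

Remark: aldehyde 3 is used as the racemate; its methyl-bearing carbon (C8 of the skeleton) is carried as an inconsequential pair of epimers in 8–12 and becomes sp2 in step 7.

Step 1
Reactants: 1 (E)-but-2-en-1-ol
Product: 3 rac-3-methylpent-4-enal, via (E)-but-2-enyl vinyl ether 2 (not isolated)
Conditions: ethyl vinyl ether (excess), Hg(OAc)2 (cat.), reflux; then concentrate, 150 °C (sealed tube)
Reagents that add atoms: ethyl vinyl ether, C=COCC
Why: Mercury-catalysed vinyl-ether exchange and Claisen rearrangement of the resulting allyl vinyl ether should deliver the γ,δ-unsaturated aldehyde; the [3,3] shift creates the methyl-bearing carbon as a racemate, which is acceptable because that carbon becomes sp2 in step 7.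

Step 2
Reactants: 4 3-methylcyclopent-2-en-1-one; 5 ethynyltrimethylsilane; 3 rac-3-methylpent-4-enal
Product: 8 (2S,3S)-2-[(1S)-1-hydroxy-3-methylpent-4-en-1-yl]-3-methyl-3-[1-(trimethylsilyl)ethenyl]cyclopentan-1-one, via silylvinylalane 6 (not isolated), via aluminium enolate 7 (not isolated)
Conditions: 5, i-Bu2AlH, hexanes/THF, 55 °C; then 4, Cu(OTf)2 (5 mol %), chiral sulfonate-bearing imidazolinium salt (NHC precursor, 5 mol %), THF, −30 → 4 °C; then 3 (excess), −78 °C; aq. potassium sodium tartrate
Reagents that add atoms: none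
Why: Hydroalumination of 5 places aluminium on the silicon-bearing carbon to give 6; the chiral NHC–copper complex then transfers this vinyl group to the β-carbon of 4 (bond C1–C10), and the diisobutylaluminium enolate 7, formed regiospecifically at C5, adds to aldehyde 3 through a closed chair-like transition state (bond C5–C6). The closest known reaction type is the NHC–Cu-catalysed enantioselective conjugate addition of silyl-substituted vinylaluminium reagents to β-substituted cyclic enones, here coupled to aldol trapping of the metal enolate (three-component tandem conjugate addition–aldol). No ring is closed in this step; the two new bonds are the ones that will flank the ring fusion, and the seven-membered ring is closed in step 6. C1 is set by the chiral catalyst, C5 by approach of the aldehyde anti to the bulky 1-(trimethylsilyl)ethenyl group on the neighbouring quaternary carbon (cis to methyl, the later trans ring fusion), and C6 by the anti-selective aldol of the ring-locked (E)-enolate. The step needs 1,4- over 1,2-addition and vinyl over isobutyl transfer, which copper catalysis and the preferred transfer of the sp2 ligand should secure, and it needs attack on the face anti to the vinyl group, which the silyl substituent enforces by making that group far larger than methyl.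

Step 3
Reactants: 8 (2S,3S)-2-[(1S)-1-hydroxy-3-methylpent-4-en-1-yl]-3-methyl-3-[1-(trimethylsilyl)ethenyl]cyclopentan-1-one
Product: 9 (1S)-3-methyl-1-{(1S,2S)-2-methyl-5-oxo-2-[1-(trimethylsilyl)ethenyl]cyclopentyl}pent-4-en-1-yl 3,4-dimethoxybenzoate
Conditions: 3,4-dimethoxybenzoyl chloride, pyridine, DMAP (cat.), CH2Cl2, 0 °C → rt
Reagents that add atoms: 3,4-dimethoxybenzoyl chloride, COc1ccc(C(Cl)=O)cc1OC
Why: DMAP-catalysed acylation (Steglich-type acyl transfer) of the only hydroxyl group should give the ester under conditions too mild for retro-aldol cleavage or β-elimination; no stereocentre is touched.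

Step 4
Reactants: 9 (1S)-3-methyl-1-{(1S,2S)-2-methyl-5-oxo-2-[1-(trimethylsilyl)ethenyl]cyclopentyl}pent-4-en-1-yl 3,4-dimethoxybenzoate
Product: 10 (1S)-1-[(1S,2R)-2-ethenyl-2-methyl-5-oxocyclopentyl]-3-methylpent-4-en-1-yl 3,4-dimethoxybenzoate
Conditions: CF3CO2H, CH2Cl2, 0 °C → rt; aq. NaHCO3
Reagents that add atoms: none
Why: Acid-mediated protodesilylation of the vinylsilane (ipso protonation to a β-silyl-stabilised cation, then loss of silicon) should unmask the plain vinyl group needed for metathesis, while ketone, ester and the terminal alkene tolerate brief exposure to CF3CO2H.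

Step 5
Reactants: 10 (1S)-1-[(1S,2R)-2-ethenyl-2-methyl-5-oxocyclopentyl]-3-methylpent-4-en-1-yl 3,4-dimethoxybenzoate
Product: 11 (1S)-1-[(1S,2R,5R)-2-ethenyl-5-hydroxy-2-methyl-5-(propan-2-yl)cyclopentyl]-3-methylpent-4-en-1-yl 3,4-dimethoxybenzoate
Conditions: i-PrMgCl, CeCl3 (anhydrous), THF, −78 °C; aq. NH4Cl
Reagents that add atoms: isopropylmagnesium chloride, CC(C)[Mg]Cl
Why: Organocerium (Grignard–CeCl3) 1,2-addition, which favours carbonyl addition over enolisation and reacts with ketones much faster than with aryl esters, should deliver isopropyl to the cyclopentanone from the face opposite the adjacent C5 side chain, so that the new tertiary hydroxyl at C4 ends up cis to that side chain.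

Step 6
Reactants: 11 (1S)-1-[(1S,2R,5R)-2-ethenyl-5-hydroxy-2-methyl-5-(propan-2-yl)cyclopentyl]-3-methylpent-4-en-1-yl 3,4-dimethoxybenzoate
Product: 12 (3R,3aS,4S,8aR)-3-hydroxy-6,8a-dimethyl-3-(propan-2-yl)-1,2,3,3a,4,5,6,8a-octahydroazulen-4-yl 3,4-dimethoxybenzoate
Conditions: second-generation Grubbs catalyst (5 mol %), CH2Cl2, 40 °C
Reagents that add atoms: none
Why: Ring-closing metathesis of the two monosubstituted alkenes, driven by loss of ethene, should close the seven-membered ring trans-fused to the cyclopentane without touching any stereocentre.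

Step 7
Reactants: 12 (3R,3aS,4S,8aR)-3-hydroxy-6,8a-dimethyl-3-(propan-2-yl)-1,2,3,3a,4,5,6,8a-octahydroazulen-4-yl 3,4-dimethoxybenzoate
Product: 14 (3R,3aS,4S,8aS)-3-hydroxy-6,8a-dimethyl-8-oxo-3-(propan-2-yl)-1,2,3,3a,4,5,8,8a-octahydroazulen-4-yl 3,4-dimethoxybenzoate, via allylic hydroperoxide 13 (not isolated)
Conditions: O2, tetraphenylporphyrin (cat.), visible light, CH2Cl2, 0 °C; then Ac2O, pyridine, DMAP (cat.), 0 °C → rt
Reagents that add atoms: oxygen, O=O
Why: Schenck ene reaction of singlet oxygen, which can abstract only the single allylic hydrogen at the methyl-bearing carbon (the other allylic carbon is quaternary), should place the hydroperoxide at C10 and shift the double bond to C8–C9 for both epimers, and Kornblum–DeLaMare-type dehydration of the secondary hydroperoxide then gives the enone.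

**Compound list**

1 | (E)-but-2-en-1-ol | C/C=C/CO | starting material
2 | (E)-but-2-enyl vinyl ether | C/C=C/COC=C | intermediate
3 | rac-3-methylpent-4-enal | C=CC(C)CC=O | intermediate
4 | 3-methylcyclopent-2-en-1-one | CC1=CC(=O)CC1 | starting material
5 | ethynyltrimethylsilane | C#C[Si](C)(C)C | starting material
6 | diisobutyl[1-(trimethylsilyl)ethenyl]aluminium | C=C([Si](C)(C)C)[Al](CC(C)C)CC(C)C | intermediate
7 | diisobutylaluminium (3S)-3-methyl-3-[1-(trimethylsilyl)ethenyl]cyclopent-1-en-1-olate | CC(C)C[Al](CC(C)C)OC1=C[C@](C)(CC1)C(=C)[Si](C)(C)C | intermediate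
8 | (2S,3S)-2-[(1S)-1-hydroxy-3-methylpent-4-en-1-yl]-3-methyl-3-[1-(trimethylsilyl)ethenyl]cyclopentan-1-one (both epimers at the chain methyl carbon) | C=CC(C)C[C@H](O)[C@H]1C(=O)CC[C@]1(C)C(=C)[Si](C)(C)C | intermediate
9 | (1S)-3-methyl-1-{(1S,2S)-2-methyl-5-oxo-2-[1-(trimethylsilyl)ethenyl]cyclopentyl}pent-4-en-1-yl 3,4-dimethoxybenzoate | C=CC(C)C[C@H](OC(=O)c1ccc(OC)c(OC)c1)[C@H]1C(=O)CC[C@]1(C)C(=C)[Si](C)(C)C | intermediate
10 | (1S)-1-[(1S,2R)-2-ethenyl-2-methyl-5-oxocyclopentyl]-3-methylpent-4-en-1-yl 3,4-dimethoxybenzoate | C=CC(C)C[C@H](OC(=O)c1ccc(OC)c(OC)c1)[C@H]1C(=O)CC[C@]1(C)C=C | intermediate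
11 | (1S)-1-[(1S,2R,5R)-2-ethenyl-5-hydroxy-2-methyl-5-(propan-2-yl)cyclopentyl]-3-methylpent-4-en-1-yl 3,4-dimethoxybenzoate | C=CC(C)C[C@H](OC(=O)c1ccc(OC)c(OC)c1)[C@H]1[C@](O)(C(C)C)CC[C@]1(C)C=C | intermediate
12 | (3R,3aS,4S,8aR)-3-hydroxy-6,8a-dimethyl-3-(propan-2-yl)-1,2,3,3a,4,5,6,8a-octahydroazulen-4-yl 3,4-dimethoxybenzoate (both C6 epimers) | COc1ccc(C(=O)O[C@H]2CC(C)C=C[C@@]3(C)CC[C@@](O)(C(C)C)[C@H]23)cc1OC | intermediate
13 | (3R,3aS,4S,8aS)-8-hydroperoxy-3-hydroxy-6,8a-dimethyl-3-(propan-2-yl)-1,2,3,3a,4,5,8,8a-octahydroazulen-4-yl 3,4-dimethoxybenzoate (both C8 epimers) | COc1ccc(C(=O)O[C@H]2CC(C)=CC(OO)[C@@]3(C)CC[C@@](O)(C(C)C)[C@H]23)cc1OC | intermediate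
14 | (3R,3aS,4S,8aS)-3-hydroxy-6,8a-dimethyl-8-oxo-3-(propan-2-yl)-1,2,3,3a,4,5,8,8a-octahydroazulen-4-yl 3,4-dimethoxybenzoate | COc1ccc(C(=O)O[C@H]2CC(C)=CC(=O)[C@@]3(C)CC[C@@](O)(C(C)C)[C@H]23)cc1OC | target

Total step count: 7. Longest linear sequence: 7 steps (1 → 3 → 8 → 9 → 10 → 11 → 12 → 14); 6 steps from enone 4.

**Steps most likely to fail**

Step 2. The aluminium enolate may add to the wrong face of the aldehyde carbonyl (syn instead of anti simple diastereoselection), so that the carbinol carbon C6 forms with the wrong configuration. The fallback sets the C6 configuration by inversion instead of by the aldol. It sets out from enolate 7 and aldehyde 3 in the same cascade and accepts the syn adduct, (2S,3S)-2-[(1R)-1-hydroxy-3-methylpent-4-en-1-yl]-3-methyl-3-[1-(trimethylsilyl)ethenyl]cyclopentan-1-one F1. Mitsunobu esterification of this adduct with 3,4-dimethoxybenzoic acid (PPh3, diisopropyl azodicarboxylate, THF) inverts C6 and installs the ester at once. The fallback comes back to the route at 9, so step 3 is skipped.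

Step 5. The hindered β-acyloxy ketone may be enolised with loss of the benzoate, the ester may be attacked, or the Grignard reagent may transfer hydride instead of adding. The fallback adds isopropyl before the ester exists. It sets out from 8, which is protodesilylated (CF3CO2H, CH2Cl2) to the hydroxy ketone (2S,3R)-3-ethenyl-2-[(1S)-1-hydroxy-3-methylpent-4-en-1-yl]-3-methylcyclopentan-1-one F2. Excess i-PrMgCl/CeCl3 then adds to the metal alkoxide of this unprotected β-hydroxy ketone, which has no leaving group and no ester, to give the diol (1R,2S,3R)-3-ethenyl-2-[(1S)-1-hydroxy-3-methylpent-4-en-1-yl]-3-methyl-1-(propan-2-yl)cyclopentan-1-ol F3. Selective acylation of the secondary hydroxyl with 3,4-dimethoxybenzoyl chloride (pyridine, DMAP) brings the fallback back at 11.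

Step 7. The ene reaction of the 1,2-disubstituted alkene with singlet oxygen may be sluggish, and photo-oxidation of the dimethoxyarene may compete. The fallback replaces the ene reaction by allylic hydroxylation and oxidative transposition. It sets out from 12: SeO2 (cat.)/t-BuOOH hydroxylates the only allylic C–H to give the tertiary allylic alcohol (3R,3aS,4S,8aR)-3,6-dihydroxy-6,8a-dimethyl-3-(propan-2-yl)-1,2,3,3a,4,5,6,8a-octahydroazulen-4-yl 3,4-dimethoxybenzoate F4. Babler–Dauben oxidative transposition with pyridinium chlorochromate (CH2Cl2) then moves the oxygen to C10 and oxidises it, and the fallback comes back at 14.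

**Further compounds**

F1 | step 2 | (2S,3S)-2-[(1R)-1-hydroxy-3-methylpent-4-en-1-yl]-3-methyl-3-[1-(trimethylsilyl)ethenyl]cyclopentan-1-one | C=CC(C)C[C@@H](O)[C@H]1C(=O)CC[C@]1(C)C(=C)[Si](C)(C)C
F2 | step 5 | (2S,3R)-3-ethenyl-2-[(1S)-1-hydroxy-3-methylpent-4-en-1-yl]-3-methylcyclopentan-1-one | C=CC(C)C[C@H](O)[C@H]1C(=O)CC[C@]1(C)C=C
F3 | step 5 | (1R,2S,3R)-3-ethenyl-2-[(1S)-1-hydroxy-3-methylpent-4-en-1-yl]-3-methyl-1-(propan-2-yl)cyclopentan-1-ol | C=CC(C)C[C@H](O)[C@H]1[C@](O)(C(C)C)CC[C@]1(C)C=C
F4 | step 7 | (3R,3aS,4S,8aR)-3,6-dihydroxy-6,8a-dimethyl-3-(propan-2-yl)-1,2,3,3a,4,5,6,8a-octahydroazulen-4-yl 3,4-dimethoxybenzoate | COc1ccc(C(=O)O[C@H]2CC(C)(O)C=C[C@@]3(C)CC[C@@](O)(C(C)C)[C@H]23)cc1OC
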